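## Retrosynthetic overview

- The target is (6R,3′R,6′R)-3′-hydroxy-ε,ε-caroten-3-one. It is disconnected at the C14′–C15′ sp2–sp2 bond into a C21 keto pentaenyl bromide (keto ring to C15′) and a C18 terminal trienyne (C14′ to the hydroxy ring); the C20′ methyl comes from Me3Al in the same operation.
- Enabling feature: C14′ is the CH end of the (E)-C13′(CH3)=C14′H alkene, which is the syn-methylmetalation pattern of a terminal alkyne. The two six-membered ε rings (C1–C6 and C1′–C6′) share the 6R configuration and differ only in oxidation level at C3/C3′, so one silyl-protected (3R,6R)-trienyne serves both halves.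
- The trienyne comes from (R)-α-ionone by enzymatic C3–H hydroxylation (3R, trans to C6), conversion of the methyl ketone to an alkyne, and carboalumination/coupling with a C4 bromoenyne. The bromide comes from the same trienyne by desilylation, carboalumination/coupling of the free alcohol with (E)-BrCH=CHI, and MnO2 oxidation.
- No ring is formed in the route: both rings are carried intact from α-ionone, and the last step is a desilylation.

Key step: step 11

Remark: (R)-(+)-α-ionone (compound 1) is taken as a purchasable enantiopure starting material; all polyene intermediates are assumed to be handled under argon in dim light.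

## Route

Step 1
Reactants: 1 (R)-α-ionone
Product: 2 (3R,6R)-3-hydroxy-α-ionone (trans)
Conditions: cytochrome P450 monooxygenase (CYP102A1 variant, E. coli whole cells or lysate), NADP+ (cat.), glucose, glucose dehydrogenase, air, phosphate buffer pH 7.5, 2% DMSO, 25 °C
Reagents that add atoms: dioxygen O=O
Why: Enzymatic allylic C–H hydroxylation by a cytochrome P450 monooxygenase is known for α-ionone and should be regioselective for C3; the active site delivers oxygen to the C3–H anti to the C6 side chain, setting 3R while C6 is untouched.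

Step 2
Reactants: 2 (3R,6R)-3-hydroxy-α-ionone
Product: 3 (3R,6R)-3-(tert-butyldimethylsilyloxy)-α-ionone
Conditions: TBSCl, imidazole, DMF, 23 °C
Reagents that add atoms: tert-butyldimethylsilyl chloride CC(C)(C)[Si](C)(C)Cl
Why: Standard silylation of a secondary allylic alcohol, which masks the hydroxyl against LDA and Me3Al in the following steps without touching either stereocentre.

Step 3
Reactants: 3 (3R,6R)-3-(tert-butyldimethylsilyloxy)-α-ionone
Product: 5 silyl-protected C13 enyne tert-butyl({(1R,4R)-4-[(1E)-but-1-en-3-yn-1-yl]-3,5,5-trimethylcyclohex-2-en-1-yl}oxy)dimethylsilane, via enol phosphate 4 (not isolated)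
Conditions: LDA (1.1 equiv), THF, −78 °C; ClP(O)(OEt)2, −78 to 23 °C; then LDA (2.3 equiv), THF, −78 to 23 °C; aq. NH4Cl
Reagents that add atoms: none
Why: Kinetic deprotonation at the methyl group (cross-conjugated enolate) rather than at the γ C6–H, O-phosphorylation and LDA-induced elimination of the enol phosphate is the established one-pot methyl ketone to terminal alkyne conversion; the C6 centre should survive because the γ-proton is not removed under kinetic control at −78 °C.

Step 4
Reactants: 6 acetylene
Product: 7 (E)-1-bromo-2-iodoethene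
Conditions: HC≡CH (gas), IBr, 48% aq. HBr, 0 °C
Reagents that add atoms: iodine monobromide BrI
Why: Electrophilic anti-addition of IBr across acetylene through an iodonium ion should give the E-dihalide, a two-carbon linchpin with two differentiated C–halogen bonds.

Step 5
Reactants: 8 ethynyltrimethylsilane; 7 (E)-1-bromo-2-iodoethene
Product: 11 (E)-(4-bromobut-3-en-1-yn-1-yl)trimethylsilane, via lithium acetylide 9 (not isolated), via alkynylzinc bromide 10 (not isolated)
Conditions: n-BuLi, THF, −78 °C; ZnBr2, 0 °C; then 7, Pd(PPh3)4 (3 mol%), THF, 0 to 23 °C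
Reagents that add atoms: none
Why: Negishi alkynyl–alkenyl coupling in which zerovalent palladium inserts into the weaker C–I bond only, with retention of the E geometry, leaving the C–Br bond for the next coupling.

Step 6
Reactants: 5 silyl-protected C13 enyne; 11 (E)-(4-bromobut-3-en-1-yn-1-yl)trimethylsilane
Product: 13 silylated trienyne tert-butyl({(1R,4R)-4-[(1E,3E,5E)-3-methyl-8-(trimethylsilyl)octa-1,3,5-trien-7-yn-1-yl]-3,5,5-trimethylcyclohex-2-en-1-yl}oxy)dimethylsilane, via dienylalane 12 (not isolated)
Conditions: Me3Al (2 equiv), Cp2ZrCl2 (0.25 equiv), ClCH2CH2Cl, 23 °C; evaporate volatiles; then 11, ZnCl2 (0.3 equiv), Pd2(dba)3 (2.5 mol%), P(2-furyl)3 (10 mol%), THF–DMF, 23 °C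
Reagents that add atoms: trimethylaluminium C[Al](C)C
Why: Zirconium-catalysed syn-methylalumination of the terminal alkyne (methyl to the internal carbon C9, aluminium to C10) followed by palladium/zinc-catalysed Negishi coupling with retention installs the C19 methyl, fixes the 9E geometry and adds four carbons in one flask.

Step 7
Reactants: 13 silylated trienyne
Product: 14 terminal trienyne tert-butyl({(1R,4R)-4-[(1E,3E,5E)-3-methylocta-1,3,5-trien-7-yn-1-yl]-3,5,5-trimethylcyclohex-2-en-1-yl}oxy)dimethylsilane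
Conditions: K2CO3 (cat.), MeOH–THF, 23 °C
Reagents that add atoms: none
Why: Methoxide-mediated protodesilylation cleaves only the alkynyl C–Si bond, while the secondary tert-butyldimethylsilyl ether is inert under these conditions.

Step 8
Reactants: 14 terminal trienyne
Product: 15 hydroxy trienyne (1R,4R)-4-[(1E,3E,5E)-3-methylocta-1,3,5-trien-7-yn-1-yl]-3,5,5-trimethylcyclohex-2-en-1-ol
Conditions: TBAF, THF, 0 to 23 °C
Reagents that add atoms: none
Why: Fluoride-induced Si–O cleavage of the secondary silyl ether is reliable and is placed at the robust trienyne stage, so that the base-sensitive dienyl bromide made in the next step never meets fluoride, while the terminal alkyne and both stereocentres stay untouched.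

Step 9
Reactants: 15 hydroxy trienyne; 7 (E)-1-bromo-2-iodoethene
Product: 17 hydroxy pentaenyl bromide (1R,4R)-4-[(1E,3E,5E,7E,9E)-10-bromo-3,7-dimethyldeca-1,3,5,7,9-pentaen-1-yl]-3,5,5-trimethylcyclohex-2-en-1-ol, via O-aluminated alkenylalane 16 (not isolated)
Conditions: Me3Al (3 equiv), Cp2ZrCl2 (0.25 equiv), ClCH2CH2Cl, 0 to 23 °C; evaporate volatiles; then 7 (2 equiv), ZnCl2 (0.3 equiv), Pd2(dba)3 (2.5 mol%), P(2-furyl)3 (10 mol%), THF–DMF, 23 °C; aq. Rochelle salt work-up
Reagents that add atoms: trimethylaluminium C[Al](C)C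
Why: The first equivalent of Me3Al turns the hydroxyl into a dimethylaluminium alkoxide, the usual way of carrying a free alcohol through zirconium-catalysed methylalumination, after which the syn-carboalumination/Negishi tandem installs the C20 methyl with 13E geometry and, by selective oxidative addition at the C–I bond of the excess dihalide, appends C15/C15′ as an (E)-alkenyl bromide; aqueous work-up returns the free alcohol.

Step 10
Reactants: 17 hydroxy pentaenyl bromide
Product: 18 keto pentaenyl bromide (4R)-4-[(1E,3E,5E,7E,9E)-10-bromo-3,7-dimethyldeca-1,3,5,7,9-pentaen-1-yl]-3,5,5-trimethylcyclohex-2-en-1-one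
Conditions: activated MnO2 (20 equiv), CH2Cl2, 23 °C, dark
Reagents that add atoms: none
Why: Heterogeneous MnO2 oxidation is selective for allylic alcohols and is known to convert the 3-hydroxy-ε ring into the 3-oxo-ε ring under neutral conditions, so the base-labile C6 centre and the alkenyl bromide should be preserved.

Step 11
Reactants: 14 terminal trienyne; 18 keto pentaenyl bromide
Product: 20 (6R,3′R,6′R)-3′-(tert-butyldimethylsilyloxy)-ε,ε-caroten-3-one, via tetraenylalane 19 (not isolated)
Conditions: 14 (1.3 equiv), Me3Al (2.6 equiv), Cp2ZrCl2 (0.3 equiv), ClCH2CH2Cl, 23 °C; evaporate volatiles; then 18 (1.0 equiv), ZnCl2 (0.3 equiv), Pd2(dba)3 (2.5 mol%), P(2-furyl)3 (10 mol%), THF–DMF, 23 °C, dark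
Reagents that add atoms: trimethylaluminium C[Al](C)C
Why: Cp2ZrCl2/Me3Al adds CH3–Al syn across the terminal alkyne of 14 with CH3 at the internal carbon (C13′) and aluminium at C14′ to give alane 19; after excess Me3Al is stripped, zerovalent palladium inserts into the C15′–Br bond of 18, the alkenyl group passes from aluminium through zinc to palladium, and reductive elimination forms the C15′–C14′ bond with retention at both alkenes. The closest known reaction type is the one-pot zirconium-catalysed carboalumination/palladium–zinc-catalysed alkenyl–alkenyl Negishi coupling used to assemble carotenoid polyenes from terminal enynes and alkenyl halides. No ring is closed and no stereocentre is created; the new stereo-elements are the 13′E geometry, fixed by syn-carbometalation with terminal regioselectivity, and the retained 15E geometry of the bromide. In this single operation the C20′ methyl, the trisubstituted 13′-alkene and the complete C40 nonaene are formed from an alkyne that is much simpler than the product and is the same building block that supplied 18. The step needs chemoselectivity for C–Br over the enone of 18 and must not remove the γ-proton at C6: excess Me3Al is evaporated before 18 is added, the alkenylzinc/alane in THF–DMF at 23 °C is a poor base and a poor carbonyl nucleophile, and coupling at an unhindered (E)-dienyl bromide is fast. The ring alkene and the conjugated triene of 14 stay untouched because only terminal alkynes undergo the zirconium-catalysed methylalumination at 23 °C, and the hydroxyl stays silylated in this step so that no aluminium alkoxide is present that could trade oxidation level with the enone by Meerwein–Ponndorf–Verley/Oppenauer hydride transfer.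

Step 12
Reactants: 20 (6R,3′R,6′R)-3′-(tert-butyldimethylsilyloxy)-ε,ε-caroten-3-one
Product: 21 (6R,3′R,6′R)-3′-hydroxy-ε,ε-caroten-3-one
Conditions: HF·pyridine, excess pyridine, THF, 0 to 23 °C, dark
Reagents that add atoms: none
Why: Pyridine-buffered HF cleaves the silyl ether without base, so the γ-epimerisable C6 of the enone ring should be safe, and the buffered acidity should be too low to ionise the allylic C3′–O bond or isomerise the polyene.

## Compound list

1 | (R)-α-ionone, (3E)-4-[(1R)-2,6,6-trimethylcyclohex-2-en-1-yl]but-3-en-2-one | CC(=O)/C=C/[C@H]1C(C)=CCCC1(C)C | starting material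
2 | (3R,6R)-3-hydroxy-α-ionone, (3E)-4-[(1R,4R)-4-hydroxy-2,6,6-trimethylcyclohex-2-en-1-yl]but-3-en-2-one | CC(=O)/C=C/[C@H]1C(C)=C[C@H](O)CC1(C)C | intermediate
3 | (3R,6R)-3-(tert-butyldimethylsilyloxy)-α-ionone | CC(=O)/C=C/[C@H]1C(C)=C[C@H](O[Si](C)(C)C(C)(C)C)CC1(C)C | intermediate
4 | diethyl (3E)-4-[(1R,4R)-4-(tert-butyldimethylsilyloxy)-2,6,6-trimethylcyclohex-2-en-1-yl]buta-1,3-dien-2-yl phosphate | C=C(OP(=O)(OCC)OCC)/C=C/[C@H]1C(C)=C[C@H](O[Si](C)(C)C(C)(C)C)CC1(C)C | intermediate (not isolated)
5 | tert-butyl({(1R,4R)-4-[(1E)-but-1-en-3-yn-1-yl]-3,5,5-trimethylcyclohex-2-en-1-yl}oxy)dimethylsilane | C#C/C=C/[C@H]1C(C)=C[C@H](O[Si](C)(C)C(C)(C)C)CC1(C)C | intermediate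
6 | acetylene | C#C | starting material
7 | (E)-1-bromo-2-iodoethene | Br/C=C/I | intermediate
8 | ethynyltrimethylsilane | C[Si](C)(C)C#C | starting material
9 | lithium (trimethylsilyl)acetylide | C[Si](C)(C)C#C[Li] | intermediate (not isolated)
10 | bromo[(trimethylsilyl)ethynyl]zinc | C[Si](C)(C)C#C[Zn]Br | intermediate (not isolated)
11 | (E)-(4-bromobut-3-en-1-yn-1-yl)trimethylsilane | C[Si](C)(C)C#C/C=C/Br | intermediate
12 | dimethyl[(1E,3E)-2-methyl-4-{(1R,4R)-4-(tert-butyldimethylsilyloxy)-2,6,6-trimethylcyclohex-2-en-1-yl}buta-1,3-dien-1-yl]alumane | C[Al](C)/C=C(C)/C=C/[C@H]1C(C)=C[C@H](O[Si](C)(C)C(C)(C)C)CC1(C)C | intermediate (not isolated)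
13 | tert-butyl({(1R,4R)-4-[(1E,3E,5E)-3-methyl-8-(trimethylsilyl)octa-1,3,5-trien-7-yn-1-yl]-3,5,5-trimethylcyclohex-2-en-1-yl}oxy)dimethylsilane | C[Si](C)(C)C#C/C=C/C=C(C)/C=C/[C@H]1C(C)=C[C@H](O[Si](C)(C)C(C)(C)C)CC1(C)C | intermediate
14 | tert-butyl({(1R,4R)-4-[(1E,3E,5E)-3-methylocta-1,3,5-trien-7-yn-1-yl]-3,5,5-trimethylcyclohex-2-en-1-yl}oxy)dimethylsilane | C#C/C=C/C=C(C)/C=C/[C@H]1C(C)=C[C@H](O[Si](C)(C)C(C)(C)C)CC1(C)C | intermediate
15 | (1R,4R)-4-[(1E,3E,5E)-3-methylocta-1,3,5-trien-7-yn-1-yl]-3,5,5-trimethylcyclohex-2-en-1-ol | C#C/C=C/C=C(C)/C=C/[C@H]1C(C)=C[C@H](O)CC1(C)C | intermediate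
16 | dimethylaluminium (1R,4R)-4-[(1E,3E,5E,7E)-8-(dimethylalumanyl)-3,7-dimethylocta-1,3,5,7-tetraen-1-yl]-3,5,5-trimethylcyclohex-2-en-1-olate | C[Al](C)/C=C(C)/C=C/C=C(C)/C=C/[C@H]1C(C)=C[C@H](O[Al](C)C)CC1(C)C | intermediate (not isolated)
17 | (1R,4R)-4-[(1E,3E,5E,7E,9E)-10-bromo-3,7-dimethyldeca-1,3,5,7,9-pentaen-1-yl]-3,5,5-trimethylcyclohex-2-en-1-ol | Br/C=C/C=C(C)/C=C/C=C(C)/C=C/[C@H]1C(C)=C[C@H](O)CC1(C)C | intermediate
18 | (4R)-4-[(1E,3E,5E,7E,9E)-10-bromo-3,7-dimethyldeca-1,3,5,7,9-pentaen-1-yl]-3,5,5-trimethylcyclohex-2-en-1-one | Br/C=C/C=C(C)/C=C/C=C(C)/C=C/[C@H]1C(C)=CC(=O)CC1(C)C | intermediate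
19 | dimethyl[(1E,3E,5E,7E)-2,6-dimethyl-8-{(1R,4R)-4-(tert-butyldimethylsilyloxy)-2,6,6-trimethylcyclohex-2-en-1-yl}octa-1,3,5,7-tetraen-1-yl]alumane | C[Al](C)/C=C(C)/C=C/C=C(C)/C=C/[C@H]1C(C)=C[C@H](O[Si](C)(C)C(C)(C)C)CC1(C)C | intermediate (not isolated)
20 | (6R,3′R,6′R)-3′-(tert-butyldimethylsilyloxy)-ε,ε-caroten-3-one | CC1=CC(=O)CC(C)(C)[C@H]1/C=C/C(C)=C/C=C/C(C)=C/C=C/C=C(C)/C=C/C=C(C)/C=C/[C@H]1C(C)=C[C@H](O[Si](C)(C)C(C)(C)C)CC1(C)C | intermediate
21 | (6R,3′R,6′R)-3′-hydroxy-ε,ε-caroten-3-one | CC1=CC(=O)CC(C)(C)[C@H]1/C=C/C(C)=C/C=C/C(C)=C/C=C/C=C(C)/C=C/C=C(C)/C=C/[C@H]1C(C)=C[C@H](O)CC1(C)C | target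

## Step count and risks

Total step count: 12. Longest linear sequence: 10 steps (1, 2, 3, 6, 7, 8, 9, 10, 11, 12).

Steps most likely to fail:

1. Step 11. Methyl or alkenyl transfer from aluminium to the enone carbonyl of 18, or removal of the γ-proton at C6 by the organometallic, could compete with cross-coupling. The fallback sets out from 14 and replaces the in-situ aluminium/zinc nucleophile by an isolated, neutral tin nucleophile. Carboalumination of 14 as in step 11 followed by iodinolysis of tetraenylalane 19 (I2, THF, −30 °C) should give the alkenyl iodide tert-butyl({(1R,4R)-4-[(1E,3E,5E,7E)-8-iodo-3,7-dimethylocta-1,3,5,7-tetraen-1-yl]-3,5,5-trimethylcyclohex-2-en-1-yl}oxy)dimethylsilane F1. Iodine–lithium exchange (t-BuLi, Et2O, −78 °C) should give the tetraenyllithium F2, which is trapped in the same flask with Bu3SnCl to give the tetraenylstannane F3. Stille coupling of F3 with 18 (Pd2(dba)3, AsPh3, DMF, 23 °C, dark) should proceed under neutral conditions that enones tolerate, and comes back to the route at 20.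

2. Step 3. LDA could remove the doubly allylic C6 proton (epimerisation or migration of the ring alkene), or the enol phosphate could eliminate incompletely. The fallback sets out from 3 and builds the chain by olefination instead of alkyne formation and carbometalation. Horner–Wadsworth–Emmons reaction with triethyl phosphonoacetate (NaH, THF) should give the ethyl (2E,4E)-3-methylpenta-2,4-dienoate F4 (the 9Z isomer removed by chromatography). Reduction with i-Bu2AlH (CH2Cl2, −78 °C) should give the dienol F5, and MnO2 oxidation the dienal F6. A second Horner–Wadsworth–Emmons reaction with diethyl [3-(trimethylsilyl)prop-2-yn-1-yl]phosphonate (LiN(SiMe3)2, THF, −78 to 0 °C) should form the 11E alkene and comes back to the route at 13, so that steps 3, 5 and 6 are bypassed.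

3. Step 1. The enzymatic hydroxylation could show insufficient regio- or diastereoselectivity, overoxidise to the 3-ketone, or give low conversion on scale.

## Further compounds

F1 | step 11 | tert-butyl({(1R,4R)-4-[(1E,3E,5E,7E)-8-iodo-3,7-dimethylocta-1,3,5,7-tetraen-1-yl]-3,5,5-trimethylcyclohex-2-en-1-yl}oxy)dimethylsilane | I/C=C(C)/C=C/C=C(C)/C=C/[C@H]1C(C)=C[C@H](O[Si](C)(C)C(C)(C)C)CC1(C)C
F2 | step 11 | [(1E,3E,5E,7E)-8-{(1R,4R)-4-(tert-butyldimethylsilyloxy)-2,6,6-trimethylcyclohex-2-en-1-yl}-2,6-dimethylocta-1,3,5,7-tetraen-1-yl]lithium | [Li]/C=C(C)/C=C/C=C(C)/C=C/[C@H]1C(C)=C[C@H](O[Si](C)(C)C(C)(C)C)CC1(C)C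
F3 | step 11 | tributyl[(1E,3E,5E,7E)-8-{(1R,4R)-4-(tert-butyldimethylsilyloxy)-2,6,6-trimethylcyclohex-2-en-1-yl}-2,6-dimethylocta-1,3,5,7-tetraen-1-yl]stannane | CCCC[Sn](CCCC)(CCCC)/C=C(C)/C=C/C=C(C)/C=C/[C@H]1C(C)=C[C@H](O[Si](C)(C)C(C)(C)C)CC1(C)C
F4 | step 3 | ethyl (2E,4E)-5-{(1R,4R)-4-(tert-butyldimethylsilyloxy)-2,6,6-trimethylcyclohex-2-en-1-yl}-3-methylpenta-2,4-dienoate | CCOC(=O)/C=C(C)/C=C/[C@H]1C(C)=C[C@H](O[Si](C)(C)C(C)(C)C)CC1(C)C
F5 | step 3 | (2E,4E)-5-{(1R,4R)-4-(tert-butyldimethylsilyloxy)-2,6,6-trimethylcyclohex-2-en-1-yl}-3-methylpenta-2,4-dien-1-ol | OC/C=C(C)/C=C/[C@H]1C(C)=C[C@H](O[Si](C)(C)C(C)(C)C)CC1(C)C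
F6 | step 3 | (2E,4E)-5-{(1R,4R)-4-(tert-butyldimethylsilyloxy)-2,6,6-trimethylcyclohex-2-en-1-yl}-3-methylpenta-2,4-dienal | O=C/C=C(C)/C=C/[C@H]1C(C)=C[C@H](O[Si](C)(C)C(C)(C)C)CC1(C)C
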